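Remark on numbering: the terpenoid half is numbered as a drimane (C4 = CMe2, C5 and C10 = ring fusion, C8 = methyl-bearing alkene carbon, C9 = CH bearing the benzylic C11); α is the face opposite the C10 methyl group, β the face of that methyl group; arene positions carry primes (C1' bears the ester).
Assumption: the ketone α-centre of 6, 7, 8 and 12 is carried as a mixture of epimers, because it becomes the planar enolate carbon C10 in step 8.

## Structural features

The target is a methyl 3,4-dihydroxybenzoate joined at C5' through one benzylic methylene (C11) to C9 of a drim-7-ene. The terpenoid half is a trans-fused decalin: ring A is saturated and holds the gem-dimethyl carbon C4, ring B is a cyclohexene with the trisubstituted C7=C8 alkene and the C8 methyl group. Three contiguous stereocentres lie on the C5–C10–C9 edge, C5 (H α), the quaternary C10 (methyl β) and C9 (H α, benzyl β), all S, and C10 is crowded from both sides by C4 (through C5) and by C9. The free catechol is air-sensitive and, under strong acid, its O4' can add to C8 of the alkene to close a chroman; the alkene can also drift to the tetrasubstituted C8=C9 position, and the methyl ester excludes strong nucleophiles late in the route. The real difficulty is the absolute and relative configuration of C5 and C10 in a carbocycle with no heteroatom on ring A to steer reagents, followed by placing H-9 on the α face while the alkene ends at C7=C8. The key step uses the fact that C5–C10 is the bond common to rings A and B and that C7–C8 lies in ring B. In an open chain with a ketone at C9 and an enoate C5=C6–C7, each of these two bonds closes a six-membered ring, so one enolate cascade can fold the whole decalin. It leaves oxygen at C7 and C9, the two carbons that later carry the alkene and the benzyl group.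

## Logic of the disconnections

30 to 29: the two aryl O–CH2OMe bonds are cut last. The catechol must stay masked through organomagnesium, palladium and Mitsunobu chemistry, and acetal ethers come off in methanolic acid, where exchange at the methyl ester is degenerate. The demand is that the acid stays mild enough not to protonate C7=C8.

29 to 26: the C9–H bond and the C7=C8 π bond are traced back to a C7–O bond and a C8=C9 alkene. The configuration of C9 is thereby relayed from C7 by a suprafacial hydrogen shift instead of being set by an uncontrolled protonation or hydrogenation. The demand is that 26 is the 7β-alcohol and that nitrogen displaces it with clean inversion.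

26 to 25 to 24: the C7–H bond is cut (hydride) and then the aryl–CO2Me bond (carbon monoxide and methanol). The ester cannot survive the organomagnesium step, so it travels as the bromide and is installed at the robust enone stage. Later steps are thereby freed from an aryl halide. The demands are 1,2-reduction from the α face and a palladium step that leaves enone and acetals alone.

24 to 15 and 21: the C9–C11 bond is cut, with the C8=C9 alkene and the C7 carbonyl traced back to an enol ether. This splits the molecule into two halves of similar size and uses the C9 carbonyl of the cascade product directly. The demand is addition of a benzylic nucleophile to a carbonyl that is both deactivated and flanked by the quaternary C10, and formation of that nucleophile without touching the aryl bromide.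

15 to 14: the O–CH3 bond is cut. The ether differentiates the two carbonyls of 14; the demand is etherification at O7 and not at O9, which is left to thermodynamic control.

14 to 12 (key): C5–C10 and C7–C8 are cut, and the bicycle unravels to one chain whose only stereocentre is destroyed on enolisation. Two rings, two skeletal bonds and two stereocentres are gained in one step. The demand is control of enolate regiochemistry, of the trans fusion and of absolute configuration. An achiral ester with an achiral base could only give racemate, so the control element is built into 12 as a chiral ester that is also the leaving group of the Claisen step.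

12 to 8 and 11, 11 to 9 and 10: the C5=C6 double bond is cut by olefination and the ester C–O bond of 11 by esterification. The chiral alcohol 9 enters with the phosphonate at no extra cost in the main line; the demand is reaction at the aldehyde only and (E) geometry.

8 to 7 to 6, 6 to 4 and 5, 4 to 3 to 1 and 2: the C10–C1 bond (ketone α-alkylation) and the C3–C4 bond (ester enolate alkylation) are cut. A hydride reagent cannot stop at the aldehyde beside a free ketone, so both carbonyls are reduced and both alcohols re-oxidised. The demand is mono-alkylation of 5 and chemoselective displacement of bromide in 2.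

21 to 19 to 18 to 17 to 16: the benzylic C–Cl bond, the aldehyde C–H bond, the two acetal O–C bonds and the O–CH3 bond are cut in turn. The methyl ether of 16 is exchanged at the start, because it could not be removed at the end beside the alkene.

## Other disconnections considered

Alternative 1: The cut runs across ring A, at C1–C10 and C4–C5, so that ring B is a preformed quinone, 2,6-dimethyl-1,4-benzoquinone A2, and ring A is added as the diene 4-methylpenta-1,3-diene A3. Forward, a chiral cationic oxazaborolidine Lewis acid would bind the less hindered carbonyl of A2 and direct A3 onto one MeC=CH unit to give the cis-fused 11-nordrima-2,7-diene-6,9-dione A1 with C10 set.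
- In its favour: both partners are simple commercial compounds, the bicycle appears in one step, and absolute control rests on a catalytic reaction class with precedent for 2,6-disubstituted quinones. On precedent for enantiocontrol and on steps to the first bicyclic intermediate it is the better plan.
- Against it here: A3 carries a Z-methyl group on the terminus that must bond to C5, so its reactive s-cis conformer is disfavoured and the new bond joins two congested carbons. A1 is cis-fused and has an oxygen at C6 and an alkene at C2=C3 that the target lacks. C5 would have to be epimerised through the C6 enol, C2=C3 hydrogenated beside the more reactive enedione alkene, C6 deoxygenated, and the benzyl group still attached at C9, where the tertiary allylic C–O bond must then be replaced by an α-hydrogen without moving C7=C8.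
- Comparison: structurally A1 already holds the C7=C8 alkene and the C8 methyl group, which the chosen plan creates by transposition. Mechanistically the cycloaddition is concerted, so its relative outcome is certain but cis, whereas the chosen cascade is stepwise and its trans outcome rests on transition-state preferences. In step economy the gain at the front would probably be spent on redox corrections, so the totals should be similar.

Alternative 2: The cut runs through the arene, at C5'–C6' and C3'–C4'. The terpenoid is taken whole as the bis(trimethylsilyl) ketene acetal A6, and the other four arene carbons with the ester come from methyl 3-bromocoumalate A5. Forward, A6 adds to A5 in an inverse-demand [4+2] reaction, the bridged lactone loses CO2, and loss of Me3SiOH aromatises the ring to the bromophenol A4.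
- In its favour: C5, C9 and C10 come from the chiral pool, so no asymmetric step and no cis/trans question arise; on stereochemical security it is clearly the better plan. The ester is present from the start, so no carbonylation is needed (equal or better), and the substitution pattern of the arene follows from the polarity of the two partners.
- Against it here: A6 must be made by oxidative degradation of a labdane and regioselective placement of the C7=C8 alkene, where dehydration of a C8 alcohol tends to give alkene isomers. The cycloaddition must accept a bulky branched substituent on the ketene acetal, and A4 carries bromine where the second hydroxyl is needed, so a C–Br to C–OH exchange on an electron-rich ortho-bromophenol remains.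
- Comparison: structurally it builds the arene and not the decalin, so it gives no entry to ring-modified analogues or to the other enantiomer, which the chosen plan reaches by changing the chain or the antipode of 9. Mechanistically the pericyclic sequence is well defined, while the chosen anionic cascade is not yet demonstrated. In step economy it should be shorter than thirteen linear steps if the degradation is efficient.

Alternative 3: The cut is the C6=C7 bond of the enone A7 (trans-fused 11,12-dinordrim-6-en-8-one). Behind it stands the keto aldehyde A8, with an acetonyl group on C10 and a formyl group on C5, and C10 is traced to enantioselective allylation of a ketone such as 2,2,6-trimethylcyclohexanone A9. Forward, KOH in methanol forms the methyl ketone enolate at C7, which adds to C6, and dehydration closes ring B.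
- In its favour: the aldol condensation is textbook chemistry with a single possible mode of closure, and the quaternary C10 comes from a catalytic enantioselective allylation of established type. On mechanistic certainty and on precedent for the asymmetric step it is the better plan.
- Against it here: the key step makes one ring and one bond and sets no stereocentre. The formyl carbon must be added to a carbonyl flanked by two quaternary carbons, and C5 then equilibrated to the trans isomer. A7 lacks the C8 methyl group and C11 and has its oxygen at C8, so the benzyl group must be brought in by alkylation at the neopentyl C9 (the β configuration is the kinetically less accessible one), the methyl group by addition at C8, and the alkene moved from C6=C7 to C7=C8.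
- Comparison: structurally the dione 14 of the chosen plan has oxygen at C7 and C9 and the C8 methyl group from the start, while A7 needs two further C–C bonds on ring B. Mechanistically the aldol is the safer closure. In step economy the alternative is unlikely to be shorter, since ring A needs about six steps before the key step and ring B at least as many after it.

Key step: step 8

## Route

Step 1
Reactants: 1 methyl isobutyrate; 2 1-bromo-3-chloropropane
Product: 3 methyl 5-chloro-2,2-dimethylpentanoate
Conditions: LiN(i-Pr)2, THF, −78 °C; then 2, −78 °C → rt
Reagents that add atoms: none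
Why: Alkylation of an ester enolate; bromide is displaced much faster than chloride, so the chloride is kept as the handle for the next step and no stereocentre is formed.

Step 2
Reactants: 3 methyl 5-chloro-2,2-dimethylpentanoate
Product: 4 methyl 5-iodo-2,2-dimethylpentanoate
Conditions: NaI, acetone, reflux
Reagents that add atoms: sodium iodide, [Na+].[I-]
Why: Finkelstein exchange driven by precipitation of NaCl; the iodide is needed because ketone enolates alkylate primary chlorides poorly.

Step 3
Reactants: 5 3-pentanone; 4 methyl 5-iodo-2,2-dimethylpentanoate
Product: 6 methyl 2,2,6-trimethyl-7-oxononanoate (racemic)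
Conditions: LiN(i-Pr)2, 5 (excess), THF, −78 °C; then 4, DMPU, −78 → −10 °C
Reagents that add atoms: none
Why: α-Alkylation of a symmetrical ketone enolate with a primary iodide; excess enolate limits dialkylation and the neopentyl ester of 4 resists Claisen attack.

Step 4
Reactants: 6 methyl 2,2,6-trimethyl-7-oxononanoate
Product: 7 2,2,6-trimethylnonane-1,7-diol (mixture of diastereomers)
Conditions: LiAlH4, THF, 0 → 50 °C; aqueous NaOH work-up
Reagents that add atoms: none
Why: Hydride reduction of ester and ketone together; no hydride reagent would stop at the aldehyde beside a free ketone, so both groups are reduced here and re-oxidised in step 5.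

Step 5
Reactants: 7 2,2,6-trimethylnonane-1,7-diol
Product: 8 2,2,6-trimethyl-7-oxononanal (racemic)
Conditions: (COCl)2, DMSO, CH2Cl2, −78 °C; Et3N, −78 → 0 °C
Reagents that add atoms: none
Why: Swern oxidation of the primary and the secondary alcohol in one operation; the aldehyde has no α-hydrogen and so can neither epimerise nor self-condense.

Step 6
Reactants: 9 5-methyl-2-(2-phenylpropan-2-yl)cyclohexan-1-ol [8-phenylmenthol, the enantiomer giving (5S,10S)-14 in step 8]; 10 2-(diethoxyphosphoryl)acetic acid
Product: 11 8-phenylmenthyl 2-(diethoxyphosphoryl)acetate
Conditions: DCC, DMAP (cat.), CH2Cl2, 0 °C → rt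
Reagents that add atoms: none
Why: Steglich esterification of a hindered secondary alcohol with an unhindered acid; no stereocentre is touched.

Step 7
Reactants: 8 2,2,6-trimethyl-7-oxononanal; 11 8-phenylmenthyl 2-(diethoxyphosphoryl)acetate
Product: 12 8-phenylmenthyl (2E)-4,4,8-trimethyl-9-oxoundec-2-enoate (both epimers at chain C8)
Conditions: 11, NaH, THF, 0 °C; then 8, 0 °C → rt
Reagents that add atoms: none
Why: Horner–Wadsworth–Emmons olefination; the stabilised phosphonate anion reacts with the aldehyde and not with the α-branched ketone, and gives the (E)-enoate.

Step 8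
Reactants: 12 8-phenylmenthyl (2E)-4,4,8-trimethyl-9-oxoundec-2-enoate
Product: 14 (4aS,8aS)-2,5,5,8a-tetramethylhexahydronaphthalene-1,3(2H,4H)-dione [(5S,10S)-11-nordrimane-7,9-dione; C8 epimers and enol], via keto ester 13 (not isolated)
Conditions: KOt-Bu (1.5 equiv), t-BuOH (5 equiv), THF (0.01 M), −20 °C → rt, then 50 °C; 1 M HCl
Reagents that add atoms: none
Why: Proposed new method: the closest known reaction types are the base-mediated Michael–Claisen annulation of ketones with acrylates to cyclohexane-1,3-diones and internal Michael additions of enolates to 8-arylmenthyl enoates, which are merged here in one tether on the following mechanistic reasoning. KOt-Bu equilibrates the two ketone enolates, and only the C10 enolate has a productive path, a 6-exo-trig Michael addition to C5 that forms C5–C10 and ring A; the C8 enolate would need an eight-membered ring, and the gem-dimethyl group at C4 leaves the enoate without γ-hydrogens. Proton transfer gives keto ester 13, in which C6 is acidic as well as C8, but the C6 enolate could only close a four-membered ring onto C9, so the C8 enolate attacks the ester carbonyl C7 (6-exo-trig acyl substitution), forms C7–C8 and ring B, and expels the alkoxide of 9. Deprotonation of the resulting 1,3-dione is the thermodynamic sink that pulls the reversible steps forward, and acid work-up returns 14 and recoverable 9. C5 is controlled by the auxiliary, whose phenyl ring stacks over one face of the s-trans enoate, so, with the hand of 9 chosen to match the required C5 configuration, C10 should add to the open Cβ si face, which places H-5 on the α face. C10 is controlled by a chair transition state with the enolate arm (C9) and the acceptor arm (C6) both pseudo-equatorial and the small methyl group pseudo-axial, which gives the trans fusion; C8 is not controlled and need not be, since it is enolised in step 9. The step needs the Claisen closure to outrun retro-Michael cleavage so that the kinetic facial preference is kept, and high dilution secures it against intermolecular Michael addition of the C8 enolate.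

Step 9
Reactants: 14 (4aS,8aS)-2,5,5,8a-tetramethylhexahydronaphthalene-1,3(2H,4H)-dione
Product: 15 (4aS,8aS)-3-methoxy-2,5,5,8a-tetramethyl-4a,5,6,7,8,8a-hexahydronaphthalen-1(4H)-one [7-methoxy-11-nordrim-7-en-9-one]
Conditions: HC(OMe)3, TsOH·H2O (cat.), MeOH, rt → 50 °C
Reagents that add atoms: trimethyl orthoformate, COC(OC)OC; methanol, CO (either can supply the methoxy group)
Why: Acid-catalysed enol etherification of a cyclic 1,3-dione under equilibrating conditions; the ether should settle at O7, because an in-plane methoxy group on C9 would clash with the substituents of the quaternary C10, and acid catalysis excludes C-methylation at C8.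

Step 10
Reactants: 16 5-bromo-2-hydroxy-3-methoxybenzaldehyde
Product: 17 5-bromo-2,3-dihydroxybenzaldehyde
Conditions: BBr3, CH2Cl2, −78 → 0 °C; H2O
Reagents that add atoms: none
Why: Lewis acid cleavage of an aryl methyl ether, helped by chelation to the neighbouring phenol; the methyl ether is exchanged now because its removal at the end would not spare the alkene.

Step 11
Reactants: 17 5-bromo-2,3-dihydroxybenzaldehyde
Product: 18 5-bromo-2,3-bis(methoxymethoxy)benzaldehyde
Conditions: MOMCl, i-Pr2NEt, CH2Cl2, 0 °C → rt
Reagents that add atoms: chloromethyl methyl ether, COCCl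
Why: Double O-alkylation of the catechol to acetal ethers, which tolerate organomagnesium, hydride, palladium and Mitsunobu reagents and leave under mild acid.

Step 12
Reactants: 18 5-bromo-2,3-bis(methoxymethoxy)benzaldehyde
Product: 19 [5-bromo-2,3-bis(methoxymethoxy)phenyl]methanol
Conditions: NaBH4, MeOH, 0 °C
Reagents that add atoms: none
Why: Borohydride reduction of the aldehyde; aryl bromide and acetals are inert.

Step 13
Reactants: 19 [5-bromo-2,3-bis(methoxymethoxy)phenyl]methanol
Product: 21 5-bromo-1-(chloromethyl)-2,3-bis(methoxymethoxy)benzene, via benzylic mesylate 20 (not isolated)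
Conditions: MsCl, Et3N, CH2Cl2, 0 °C; then LiCl, THF, rt
Reagents that add atoms: lithium chloride, [Li+].[Cl-] (chloride released from methanesulfonyl chloride, CS(=O)(=O)Cl, can serve as well)
Why: Mesylation and SN2 displacement by chloride under non-acidic conditions, which spares the acetals; the chloride is chosen because benzylic chlorides give organomagnesium reagents with little homocoupling.

Step 14
Reactants: 15 7-methoxy-11-nordrim-7-en-9-one; 21 5-bromo-1-(chloromethyl)-2,3-bis(methoxymethoxy)benzene
Product: 24 (5S,10S)-11-[5-bromo-2,3-bis(methoxymethoxy)phenyl]drim-8-en-7-one, via benzylmagnesium chloride 22 (not isolated), via tertiary carbinol 23 (not isolated)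
Conditions: 21, Mg, Et2O, 0 °C; then 15, LaCl3·2LiCl, THF, 0 °C → rt; then 0.5 M aq. HCl, THF, 0 °C → rt
Reagents that add atoms: water, O
Why: Stork–Danheiser sequence: 1,2-addition of a Grignard reagent to the carbonyl of a vinylogous ester, then acid hydrolysis of the enol ether with loss of water, which moves the enone to C8=C9–C7=O and erases the C9 carbinol centre. Magnesium inserts into the benzylic C–Cl bond in ether far faster than into the aryl C–Br bond, and the lanthanum salt favours addition over deprotonation at the hindered carbonyl.

Step 15
Reactants: 24 (5S,10S)-11-[5-bromo-2,3-bis(methoxymethoxy)phenyl]drim-8-en-7-one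
Product: 25 methyl 3,4-bis(methoxymethoxy)-5-[(5S,10S)-7-oxodrim-8-en-11-yl]benzoate
Conditions: Pd(OAc)2 (cat.), Xantphos (cat.), CO (1 atm), Et3N, MeOH–toluene, 70 °C
Reagents that add atoms: carbon monoxide, [C-]#[O+]; methanol, CO
Why: Palladium-catalysed alkoxycarbonylation of an aryl bromide (oxidative addition to zerovalent palladium, CO insertion, methanolysis); it is placed at the robust enone stage so that no aryl halide remains for the later steps.

Step 16
Reactants: 25 methyl 3,4-bis(methoxymethoxy)-5-[(5S,10S)-7-oxodrim-8-en-11-yl]benzoate
Product: 26 methyl 5-[(5S,7S,10S)-7-hydroxydrim-8-en-11-yl]-3,4-bis(methoxymethoxy)benzoate (7β-alcohol)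
Conditions: NaBH4, CeCl3·7H2O, MeOH, −20 → 0 °C
Reagents that add atoms: none
Why: Luche 1,2-reduction of the enone; hydride should enter along the axial trajectory on the α face and give the pseudo-equatorial 7β-alcohol (7S), while the benzoate ester is not reduced.

Step 17
Reactants: 26 methyl 5-[(5S,7S,10S)-7-hydroxydrim-8-en-11-yl]-3,4-bis(methoxymethoxy)benzoate
Product: 29 methyl 3,4-bis(methoxymethoxy)-5-[(5S,9S,10S)-drim-7-en-11-yl]benzoate, via sulfonyl hydrazone adduct 27 (not isolated), via allylic diazene 28 (not isolated)
Conditions: IPNBSH (2-O2NC6H4SO2NHN=CMe2), PPh3, DEAD, THF, 0 °C → rt; then CF3CH2OH–H2O (1:1), rt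
Reagents that add atoms: none
Why: Mitsunobu displacement by the sulfonyl hydrazone nitrogen inverts C7 (7α-N); solvolysis of the hydrazone and loss of sulfinate give the 7α-diazene, which expels N2 in a suprafacial retro-ene step that delivers hydrogen to the α face of C9 and moves the alkene to C7=C8 (reductive 1,3-transposition). C9 is thus set S by relay from C7.

Step 18
Reactants: 29 methyl 3,4-bis(methoxymethoxy)-5-[(5S,9S,10S)-drim-7-en-11-yl]benzoate
Product: 30 methyl 3,4-dihydroxy-5-{[(1S,4aS,8aS)-2,5,5,8a-tetramethyl-1,4,4a,5,6,7,8,8a-octahydronaphthalen-1-yl]methyl}benzoate (target)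
Conditions: HCl (conc., 5 equiv), MeOH (degassed), rt → 40 °C
Reagents that add atoms: none
Why: Acid-catalysed acetal exchange removes both methoxymethyl groups as dimethoxymethane; methanol makes ester exchange degenerate, and dilute acid at this temperature is the regime in which ortho-prenyl phenols survive the same deprotection, so C7=C8 should neither migrate nor capture O4'.

## Compound list

1 | methyl isobutyrate | COC(=O)C(C)C | starting material
2 | 1-bromo-3-chloropropane | ClCCCBr | starting material
3 | methyl 5-chloro-2,2-dimethylpentanoate | COC(=O)C(C)(C)CCCCl | intermediate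
4 | methyl 5-iodo-2,2-dimethylpentanoate | COC(=O)C(C)(C)CCCI | intermediate
5 | 3-pentanone | CCC(=O)CC | starting material
6 | methyl 2,2,6-trimethyl-7-oxononanoate (racemic) | CCC(=O)C(C)CCCC(C)(C)C(=O)OC | intermediate
7 | 2,2,6-trimethylnonane-1,7-diol (diastereomer mixture) | CCC(O)C(C)CCCC(C)(C)CO | intermediate
8 | 2,2,6-trimethyl-7-oxononanal (racemic) | CCC(=O)C(C)CCCC(C)(C)C=O | intermediate
9 | 5-methyl-2-(2-phenylpropan-2-yl)cyclohexan-1-ol, 8-phenylmenthol (one enantiomer; auxiliary drawn without its configuration here and in 11–13) | OC1CC(C)CCC1C(C)(C)c1ccccc1 | starting material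
10 | 2-(diethoxyphosphoryl)acetic acid | CCOP(=O)(CC(=O)O)OCC | starting material
11 | 8-phenylmenthyl 2-(diethoxyphosphoryl)acetate | CCOP(=O)(CC(=O)OC1CC(C)CCC1C(C)(C)c1ccccc1)OCC | intermediate
12 | 8-phenylmenthyl (2E)-4,4,8-trimethyl-9-oxoundec-2-enoate (both epimers at chain C8) | CCC(=O)C(C)CCCC(C)(C)/C=C/C(=O)OC1CC(C)CCC1C(C)(C)c1ccccc1 | intermediate
13 | 8-phenylmenthyl 2-[(1S,2S)-2,6,6-trimethyl-2-propanoylcyclohexyl]acetate (not isolated) | CCC(=O)[C@@]1(C)CCCC(C)(C)[C@@H]1CC(=O)OC1CC(C)CCC1C(C)(C)c1ccccc1 | intermediate
14 | (4aS,8aS)-2,5,5,8a-tetramethylhexahydronaphthalene-1,3(2H,4H)-dione, (5S,10S)-11-nordrimane-7,9-dione (C8 epimers and enol) | O=C1C(C)C(=O)C[C@H]2C(C)(C)CCC[C@]12C | intermediate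
15 | (4aS,8aS)-3-methoxy-2,5,5,8a-tetramethyl-4a,5,6,7,8,8a-hexahydronaphthalen-1(4H)-one, 7-methoxy-11-nordrim-7-en-9-one | O=C1C(C)=C(OC)C[C@H]2C(C)(C)CCC[C@]12C | intermediate
16 | 5-bromo-2-hydroxy-3-methoxybenzaldehyde | COc1cc(Br)cc(C=O)c1O | starting material
17 | 5-bromo-2,3-dihydroxybenzaldehyde | Oc1cc(Br)cc(C=O)c1O | intermediate
18 | 5-bromo-2,3-bis(methoxymethoxy)benzaldehyde | COCOc1cc(Br)cc(C=O)c1OCOC | intermediate
19 | [5-bromo-2,3-bis(methoxymethoxy)phenyl]methanol | COCOc1cc(Br)cc(CO)c1OCOC | intermediate
20 | [5-bromo-2,3-bis(methoxymethoxy)phenyl]methyl methanesulfonate (not isolated) | COCOc1cc(Br)cc(COS(C)(=O)=O)c1OCOC | intermediate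
21 | 5-bromo-1-(chloromethyl)-2,3-bis(methoxymethoxy)benzene | COCOc1cc(Br)cc(CCl)c1OCOC | intermediate
22 | {[5-bromo-2,3-bis(methoxymethoxy)phenyl]methyl}magnesium chloride (not isolated) | COCOc1cc(Br)cc(C[Mg]Cl)c1OCOC | intermediate
23 | (5S,10S)-11-[5-bromo-2,3-bis(methoxymethoxy)phenyl]-7-methoxydrim-7-en-9-ol (C9 epimers, not isolated) | COC1=C(C)C(O)(Cc2cc(Br)cc(OCOC)c2OCOC)[C@@]2(C)CCCC(C)(C)[C@@H]2C1 | intermediate
24 | (5S,10S)-11-[5-bromo-2,3-bis(methoxymethoxy)phenyl]drim-8-en-7-one | O=C1C[C@H]2C(C)(C)CCC[C@]2(C)C(Cc2cc(Br)cc(OCOC)c2OCOC)=C1C | intermediate
25 | methyl 3,4-bis(methoxymethoxy)-5-[(5S,10S)-7-oxodrim-8-en-11-yl]benzoate | O=C1C[C@H]2C(C)(C)CCC[C@]2(C)C(Cc2cc(C(=O)OC)cc(OCOC)c2OCOC)=C1C | intermediate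
26 | methyl 5-[(5S,7S,10S)-7-hydroxydrim-8-en-11-yl]-3,4-bis(methoxymethoxy)benzoate (7β-OH) | O[C@H]1C[C@H]2C(C)(C)CCC[C@]2(C)C(Cc2cc(C(=O)OC)cc(OCOC)c2OCOC)=C1C | intermediate
27 | methyl 3,4-bis(methoxymethoxy)-5-{(5S,7R,10S)-7-[1-(2-nitrobenzenesulfonyl)-2-(propan-2-ylidene)hydrazinyl]drim-8-en-11-yl}benzoate (7α-N, not isolated) | CC(C)=NN([C@@H]1C[C@H]2C(C)(C)CCC[C@]2(C)C(Cc2cc(C(=O)OC)cc(OCOC)c2OCOC)=C1C)S(=O)(=O)c1ccccc1[N+](=O)[O-] | intermediate
28 | methyl 5-[(5S,7R,10S)-7-diazenyldrim-8-en-11-yl]-3,4-bis(methoxymethoxy)benzoate (7α-diazene, not isolated) | N=N[C@@H]1C[C@H]2C(C)(C)CCC[C@]2(C)C(Cc2cc(C(=O)OC)cc(OCOC)c2OCOC)=C1C | intermediate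
29 | methyl 3,4-bis(methoxymethoxy)-5-[(5S,9S,10S)-drim-7-en-11-yl]benzoate | COC(=O)c1cc(OCOC)c(OCOC)c(C[C@H]2C(C)=CC[C@H]3C(C)(C)CCC[C@]23C)c1 | intermediate
30 | methyl 3,4-dihydroxy-5-{[(1S,4aS,8aS)-2,5,5,8a-tetramethyl-1,4,4a,5,6,7,8,8a-octahydronaphthalen-1-yl]methyl}benzoate | COC(=O)c1cc(O)c(O)c(C[C@H]2C(C)=CC[C@H]3C(C)(C)CCC[C@]23C)c1 | target

## Step count and least certain steps

Total step count: 18. Longest linear sequence: 13 steps (steps 1–5, 7–9 and 14–18).

Step 8 (key step, proposed new method).
- What may go wrong: loss of auxiliary control through reversibility. If retro-Michael cleavage competes with a slow Claisen closure on the hindered ester, the two C5 epimers of 13 equilibrate and the facial preference is eroded. A competing potassium-bridged s-cis enoate would expose the opposite face, and closure through a chair with the enolate arm axial would give cis fusion.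
- Fallback (known chemistry, resolution in place of auxiliary control), setting out from 8 and coming back at 24. 8 is olefinated with trimethyl phosphonoacetate (NaH, THF) to methyl (E)-4,4,8-trimethyl-9-oxoundec-2-enoate F1. KOt-Bu in t-BuOH–THF then effects the internal Michael addition of the ketone enolate to the enoate and the Claisen closure of the resulting δ-keto ester, two individually known reactions that can be run in one flask or in two. This gives 14 together with its enantiomer, (4aR,8aR)-2,5,5,8a-tetramethylhexahydronaphthalene-1,3(2H,4H)-dione F2. The racemate is condensed with (1R,2S,5R)-menthol (TsOH, toluene, water separator) to the diastereomeric enol ethers, the menthyl enol ether of 14 F3 and the menthyl enol ether of the enantiomer F4, which are separated by crystallisation or chromatography. F3 takes the place of 15 in step 14 and gives 24 with release of menthol.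

Step 14.
- What may go wrong: slow 1,2-addition to a carbonyl that is deactivated as a vinylogous ester and flanked by the quaternary C10, so that deprotonation at C6 or homocoupling of the benzylic reagent takes over; partial insertion of magnesium into the C–Br bond.
- Fallback (the C11–aryl bond is made instead of the C9–C11 bond), setting out from 15 and coming back at 25. MeLi, small enough for the hindered carbonyl, is added to 15 and acid work-up gives (5S,10S)-drim-8-en-7-one F5. Radical bromination at the γ-methyl group (NBS, AIBN, PhCF3, reflux) gives 11-bromodrim-8-en-7-one F6. Purchased methyl 3-bromo-4,5-dihydroxybenzoate F7 is converted with MOMCl and i-Pr2NEt into methyl 3-bromo-4,5-bis(methoxymethoxy)benzoate F8, and Miyaura borylation (B2pin2, PdCl2(dppf), KOAc, dioxane, 80 °C) gives methyl 3,4-bis(methoxymethoxy)-5-(4,4,5,5-tetramethyl-1,3,2-dioxaborolan-2-yl)benzoate F9. Allyl–aryl Suzuki coupling of F6 with F9 (Pd(PPh3)4, K2CO3, THF–H2O, 60 °C) gives 25 directly, so that step 15 is not needed.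

Step 17.
- What may go wrong: slow Mitsunobu displacement at a secondary allylic alcohol next to the tetrasubstituted alkene, with elimination to a 6,8-diene in place of substitution; incomplete inversion would carry the wrong configuration to C9.
- Fallback (hydride transfer within a π-allyl palladium complex instead of a diazene), setting out from 26 and coming back at 29. 26 is formylated with retention (HCO2H, DCC, DMAP) to the 7β-formate of 26 F10. With Pd(OAc)2 and n-Bu3P in dioxane at reflux, zerovalent palladium ionises the formate from the α face, decarboxylation leaves a palladium hydride, and hydride transfer to the more substituted terminus C9 on the α face gives 29 with the alkene at C7=C8.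

Step 16.
- What may go wrong: poor facial selectivity of hydride addition at C7; the 7α epimer would deliver hydrogen to the β face of C9 in step 17.
- Fallback (correction by inversion instead of by selectivity), setting out from 25 and coming back at 26. The 7α-epimer of 26 F11 formed from 25 is separated and inverted by Mitsunobu esterification with 4-nitrobenzoic acid (PPh3, DEAD, THF) to the 7β-(4-nitrobenzoate) of 26 F12, and methanolysis (K2CO3, MeOH) gives 26.

## Further compounds

F1 | step 8 | methyl (E)-4,4,8-trimethyl-9-oxoundec-2-enoate | CCC(=O)C(C)CCCC(C)(C)/C=C/C(=O)OC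
F2 | step 8 | (4aR,8aR)-2,5,5,8a-tetramethylhexahydronaphthalene-1,3(2H,4H)-dione (enantiomer of 14) | O=C1C(C)C(=O)C[C@@H]2C(C)(C)CCC[C@@]12C
F3 | step 8 | (4aS,8aS)-3-[(1R,2S,5R)-menthyloxy]-2,5,5,8a-tetramethyl-4a,5,6,7,8,8a-hexahydronaphthalen-1(4H)-one (menthyl enol ether of 14) | O=C1C(C)=C(O[C@@H]2C[C@H](C)CC[C@H]2C(C)C)C[C@H]2C(C)(C)CCC[C@]12C
F4 | step 8 | (4aR,8aR)-3-[(1R,2S,5R)-menthyloxy]-2,5,5,8a-tetramethyl-4a,5,6,7,8,8a-hexahydronaphthalen-1(4H)-one (menthyl enol ether of F2) | O=C1C(C)=C(O[C@@H]2C[C@H](C)CC[C@H]2C(C)C)C[C@@H]2C(C)(C)CCC[C@@]12C
F5 | step 14 | (5S,10S)-drim-8-en-7-one | O=C1C[C@H]2C(C)(C)CCC[C@]2(C)C(C)=C1C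
F6 | step 14 | (5S,10S)-11-bromodrim-8-en-7-one | O=C1C[C@H]2C(C)(C)CCC[C@]2(C)C(CBr)=C1C
F7 | step 14 | methyl 3-bromo-4,5-dihydroxybenzoate (purchased) | COC(=O)c1cc(O)c(O)c(Br)c1
F8 | step 14 | methyl 3-bromo-4,5-bis(methoxymethoxy)benzoate | COCOc1cc(C(=O)OC)cc(Br)c1OCOC
F9 | step 14 | methyl 3,4-bis(methoxymethoxy)-5-(4,4,5,5-tetramethyl-1,3,2-dioxaborolan-2-yl)benzoate | COCOc1cc(C(=O)OC)cc(B2OC(C)(C)C(C)(C)O2)c1OCOC
F10 | step 17 | methyl 5-[(5S,7S,10S)-7-(formyloxy)drim-8-en-11-yl]-3,4-bis(methoxymethoxy)benzoate (7β-formate of 26) | O=CO[C@H]1C[C@H]2C(C)(C)CCC[C@]2(C)C(Cc2cc(C(=O)OC)cc(OCOC)c2OCOC)=C1C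
F11 | step 16 | methyl 5-[(5S,7R,10S)-7-hydroxydrim-8-en-11-yl]-3,4-bis(methoxymethoxy)benzoate (7α-epimer of 26) | O[C@@H]1C[C@H]2C(C)(C)CCC[C@]2(C)C(Cc2cc(C(=O)OC)cc(OCOC)c2OCOC)=C1C
F12 | step 16 | methyl 3,4-bis(methoxymethoxy)-5-[(5S,7S,10S)-7-(4-nitrobenzoyloxy)drim-8-en-11-yl]benzoate | O=C(O[C@H]1C[C@H]2C(C)(C)CCC[C@]2(C)C(Cc2cc(C(=O)OC)cc(OCOC)c2OCOC)=C1C)c1ccc([N+](=O)[O-])cc1
A1 | alternative 1 | cis-fused 11-nordrima-2,7-diene-6,9-dione (5β-H, 10β-methyl) | O=C1C(C)=CC(=O)[C@@H]2C(C)(C)C=CC[C@]12C
A2 | alternative 1 | 2,6-dimethyl-1,4-benzoquinone | CC1=CC(=O)C=C(C)C1=O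
A3 | alternative 1 | 4-methylpenta-1,3-diene | C=CC=C(C)C
A4 | alternative 2 | methyl 3-bromo-4-hydroxy-5-[(5S,9S,10S)-drim-7-en-11-yl]benzoate | COC(=O)c1cc(Br)c(O)c(C[C@H]2C(C)=CC[C@H]3C(C)(C)CCC[C@]23C)c1
A5 | alternative 2 | methyl 3-bromo-2-oxo-2H-pyran-5-carboxylate (methyl 3-bromocoumalate) | COC(=O)C1=COC(=O)C(Br)=C1
A6 | alternative 2 | bis(trimethylsilyl) ketene acetal of 3-[(5S,9S,10S)-11-nordrim-7-en-9-yl]propanoic acid | C[Si](C)(C)OC(O[Si](C)(C)C)=CC[C@H]1C(C)=CC[C@H]2C(C)(C)CCC[C@]12C
A7 | alternative 3 | trans-fused (5S,10R)-11,12-dinordrim-6-en-8-one | O=C1C=C[C@H]2C(C)(C)CCC[C@]2(C)C1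
A8 | alternative 3 | (1S,2R)-2,6,6-trimethyl-2-(2-oxopropyl)cyclohexane-1-carbaldehyde | CC(=O)C[C@@]1(C)CCCC(C)(C)[C@@H]1C=O
A9 | alternative 3 | 2,2,6-trimethylcyclohexanone | CC1CCCC(C)(C)C1=O
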